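(The runs were generated by integration on assumed constants; noise was put on by code.)

The excess of Lx over its last reading shrinks by a ratio of 4.00 from 10.0 min to 60.0 min in this flask, as read through the scatter. Dx and Wa give Lx, and Lx then falls towards a rest.

common to all: Dx 0.50 M
- oak: Wa 1.2 equiv; the very flask that is asked about, followed so far
- flask: Wa 1.20 equiv; time 2.5 h

oak run (percent of the Dx charged)

| time / min | Lx / % |
|---|---|
| 10.0 | 43.9 |
| 30.0 | 38.7 |
| 60.0 | 31.6 |
| 80.0 | 30.1 |
| 120 | 27.5 |

(standard deviation of a reading: 1 percentage point)

- what is taken out of Lx is counted as made
- additions bring no volume worth counting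

- autumn: at 2.5 h add Dx, 50.0% of the amount charged, then wait 50 min
- midnight: at 2.5 h add Wa, 50.0% of the amount charged, then wait 50 min
- dusk: at 2.5 h take out 90% of the Lx then present, then wait 50 min
- winter: change nothing and wait 50 min more

- Lx, in percent of the Dx first charged, at 2.5 h
- the remedy with the largest gain of Lx, or "none" below 2 percentage points (autumn / midnight / dusk / winter / none)
- Lx present, with what was taken out counted in, in percent of the Dx first charged, after autumn
- Lx present, with what was taken out counted in, in percent of the Dx first charged, after dusk

A quarter of the excess is left after two half-lives, so I read: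

h = 25.0 min

n = dt / h = 2.00

I call n the half-life count: the time waited over h. From it I estimate the share of the Lx taken out that this flask regains in the wait after dusk, here 75.0%.

I take c(Lx) at 2.5 h as the last reading, 27.5%, give or take 1 percentage point. Then I bracket dusk, with what is taken out counted in.

No Lx comes back: 27.5%

Lx returns to its old level: 52.2%

Count applied: 46.1%

The forecast gives 26.5% now, 34% after autumn, 39% after dusk, and dusk as best: “Removing Lx pulls much more through”. Its dusk value lies inside my bracket, but lower than my count.

The flask gives 28.4% now, 36.3% after autumn, 44.5% after dusk, and dusk as best, with a gain of 16 points.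

    Lx ⇌ Ry (K = 1.40, k = 3.30 × 10⁻⁴ /s)
    Dx + Wa ⇌ Lx (K = 8.10 /M, k = 0.340 /M/s)
    Dx + Wa ⇌ Aj (K = 4.40 /M, k = 0.0490 /M/s)

In this flask the step from Lx to Ry relaxes with a half-life of 20.4 min, shorter than the 2.5 h of the run, and the slowest mode of the flask as it stands at 150 min has a half-life of 28.9 min. My count of 2.00 gave 75.0%, and dusk brings this flask back 63.3% of what was taken out. With my h taken over, the neighbour flask with 3.00 equiv of Wa counts 6.00 over its 2.5 h, and it holds Ry over Lx at 1.35, about as this flask does, at 1.34.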